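Follow the free monomer.

| flask | free monomer | initiator | temperature | remark | time |
|---|---|---|---|---|---|
| east | 0.034 M | 0.12 mM | 60 °C | run made earlier |  |
| west | 0.075 M | 0.12 mM | 78 °C | run made earlier |  |
| north-west | 0.050 M | 0.18 mM | 60 °C | run made earlier |  |
| autumn | 0.050 M | 0.12 mM |  | at 65 °C until 1.0 min, from then on at 90 °C | 2.0 min |
| spring | 0.050 M | 0.12 mM | 65 °C |  | 2.0 min |
| dusk | 0.050 M | 0.12 mM | 90 °C |  | 2.0 min |

east run (percent of the free monomer charged)

| time / min | monomer in chains / % | free monomer / % |
|---|---|---|
| 0.200 | 0.8 | 99.5 |
| 0.333 | 0.5 | 98.2 |
| 0.417 | 0.8 | 98.3 |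
| 0.667 | 2.4 | 96.4 |
| 1.00 | 7.0 | 92.4 |
| 1.50 | 13.2 | 85.5 |
| 2.50 | 29.1 | 67.5 |

west run (percent of the free monomer charged)

| time / s | monomer in chains / % | free monomer / % |
|---|---|---|
| 10.0 | 2.6 | 95.6 |
| 12.0 | 3.2 | 93.7 |
| 20.0 | 7.8 | 88.0 |
| 30.0 | 16.2 | 78.5 |
| 50.0 | 33.6 | 59.9 |
| 80.0 | 54.6 | 36.8 |

north-west run (percent of the free monomer charged)

| time / min | monomer in chains / % | free monomer / % |
|---|---|---|
| 0.200 | 0.1 | 99.8 |
| 0.667 | 6.5 | 92.9 |
| 1.00 | 12.9 | 85.1 |
| 1.50 | 25.3 | 72.1 |
| 2.50 | 48.6 | 49.7 |

(readings scatter by 0.5 percentage points)

- percent here means free monomer units held: one self-condensation product counts as two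
- what is said of monomer in chains includes crystals
- crystals is a solid; its amount is given per volume of the solution
- what may be going on: crystals <-> monomer in chains; free monomer + initiator -> living end + monomer in chains; free monomer + living end -> monomer in chains + living end; 2 free monomer -> self-condensation product

* which flask leads in amount of monomer in chains, in percent of the free monomer charged ("all alike" within 1.5 percentage points) (autumn / spring / dusk / all alike)
* how much monomer in chains is there at the end, in percent of the free monomer charged: autumn
* how much monomer in chains is there at the end, in percent of the free monomer charged: spring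
* how much monomer in chains is there at the end, in percent of the free monomer charged: dusk

How much of the free monomer that leaves goes astray? Chains and free monomer together fall short of the charge by what self-condensation took. West at 80.0 s shows a clear gap: 8.60% of the charge beside 54.6% in chains, read with a scatter of 0.5 percentage points per reading. The self-condensation step takes free monomer in pairs and the chain step takes it once per living end, so the ratio of the two, a selectivity factor, is scaled here, at fixed temperature, with free monomer charged over initiator charged. West's ratio, brought to the charge of the three new flasks with west's temperature left in it, gives 0.105, the loss ratio: units in self-condensation product per unit in chains.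

Does this correction change the order? A charge split at that ratio puts 90.5% in chains at full conversion, so the reckoning here treats the loss as a correction and lets the order of chains follow conversion.

How fast is conversion, then? West at 78 °C, charged with 0.075 M, has free monomer down to 59.9% after 50.0 s, lower than the 67.5% of east at 60 °C, charged with 0.034 M, in a third of the time; the two runs differ in charge as well as in temperature, so this reading of the heat is an estimate. Dusk stands at 90 °C throughout, autumn reaches that temperature from 1.0 min on, and spring stays at 65 °C, so the order reckoned here is dusk, autumn, spring, with dusk under that split.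

The forecast, reading “slow initiation followed by living growth”, names dusk and gives dusk 81% (72% to 88%), autumn 72% (63% to 79%) and spring 37% (33% to 41%). Its high end for dusk stays below the split reckoned here.

The simulation puts dusk first: dusk 83.2%, autumn 69.9%, spring 38.0%.

    crystals ⇌ monomer in chains, rate k1*(cs1 - [monomer in chains]) while solid is left; crystals form when [monomer in chains] > cs1 (solubility = 41.0 mM, k = 0.268 s⁻¹)
    free monomer + initiator → living end + monomer in chains (k = 0.894 M⁻¹ s⁻¹, Ea = 61.0 kJ mol⁻¹)
    free monomer + living end → monomer in chains + living end, rate k3*[living end]*[free monomer] (k = 233 M⁻¹ s⁻¹, Ea = 40.0 kJ mol⁻¹)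
    2 free monomer → self-condensation product (k = 0.0309 M⁻¹ s⁻¹, Ea = 78.0 kJ mol⁻¹)
    (constants at 90 °C)

Autumn holds 7.42% of its charge as self-condensation product beside 69.9% in chains, a ratio of 0.106 against the 0.105 carried from west. Dusk stops short through the loss step and the time allowed acting together: without the loss step it reaches 91.9%, and at tenfold time 90.5%. The neighbour of autumn with 2.0 × 10⁻⁴ M of initiator has its loss ratio scaled to 0.0630, and that flask holds 5.27% as self-condensation product beside 84.0% in chains, a ratio of 0.0627.

The data are calculated with constants of no real substance, and the scatter is random.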